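(The readings were computed on assumed constants; the scatter is artificial.)

If starting material (S) and target (T) with released group (R) stand at their balance, a pre-equilibrium, then the earlier runs give me one number to take to the flask charged with 10 mM.

| flask | starting material | remark | time |
|---|---|---|---|
| Thursday's | 5 mM | run made earlier |  |
| Saturday's | 7.5 mM | run made earlier |  |
| flask | 10 mM |  | 25 min |

| run | time / min | target / % | starting material / % |
|---|---|---|---|
| Thursday's | 0.333 | 63.5 | 28.7 |
| Thursday's | 0.667 | 78.6 | 12.4 |
| Thursday's | 1.33 | 81.5 | 8.1 |
| Thursday's | 3.00 | 79.1 | 7.3 |
| Thursday's | 6.00 | 75.5 | 7.4 |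
| Thursday's | 15.0 | 66.3 | 5.7 |
| Thursday's | 30.0 | 55.9 | 4.7 |
| Saturday's | 0.333 | 61.4 | 27.7 |
| Saturday's | 0.667 | 73.1 | 13.8 |
| Saturday's | 1.33 | 74.7 | 10.1 |
| Saturday's | 3.00 | 71.2 | 8.9 |
| Saturday's | 6.00 | 64.4 | 8.9 |
| Saturday's | 15.0 | 52.1 | 5.2 |
| Saturday's | 30.0 | 41.0 | 4.5 |

(readings scatter by 0.3 percentage points)

- percentages count the starting material that a species holds: one side product or self-condensation product counts as two
- what was read earlier has a scatter of 0.3 percentage points, one standard deviation
- reactions considered so far: starting material <-> target + released group; starting material + target -> side product; 2 starting material -> self-condensation product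

- time, not beyond 25 min, at which the flask holds most target
- the amount of target, in percent of the starting material charged, at that time
- earliest time at which at least nineteen twentieths of that best amount are there, in min
- latest time at which they still are, in min

I read that number at 1.33 min, where each run shows its highest target reading. With T and S as fractions of the charge c, and R not read, I set R equal to cT, as the first step makes one of each, and I neglect the target already taken into side product:

Q = cT²/S: Thursday's 41.0 mM, Saturday's 41.4 mM, mean 41.2 mM

This Q, the product of T and R in millimolar over S in millimolar at balance, serves my second way. My first way does without it and runs a straight line through the two target readings against charge: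

T = 67.9 %

For the second way, the part that is neither T nor S is 10.4 % on Thursday and 15.2 % on Saturday, growing in step with the charge, so I take 20.3 % for the flask. Then T = 1 − L − S and S = cT²/Q, and I go round from Saturday's S:

S = 10.1 %, T = 69.6 %
S = 11.8 %, T = 68.0 %
S = 11.2 %, T = 68.5 %

The two ways part by 0.60 percentage points. They share readings, but the first uses T and the second uses S as well, so I commit to about 68.5 % at 1.33 min in the flask as my estimate of the amount near its peak.

The forecast gives 69.7 % at 1 min, with 0.5 min and 2.3 min as the edges; it reads "It then settles near the equilibrium T·R/S ≈ 46 mM in both runs", where I read 41.2 mM.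

The flask gives 69.5 % at 0.906 min, with edges at 0.505 min and 2.09 min.

    starting material ⇌ target + released group (K = 0.0420 M, k = 3.60 /min)
    starting material + target → side product (k = 21.0 /M/min)
    2 starting material → self-condensation product (k = 51.0 /M/min)

At 0.906 min the flask holds T 69.5 % and R 7.20 mM, from which Q foretells S of 12.1 %, and 12.4 % stands there. The half-life of target in the flask by its step with S is 4.9 min at 0.0892 min but 81 min at 25.0 min, far longer, with S down to 4.10 %. In the neighbour flask charged with 2.5 mM, T 80.3 % and R 2.15 mM at 25.0 min give by Q an S of 4.19 %, and that flask holds 4.05 %.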